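The target is epiafzelechin-(4β→8)-epiafzelechin-(4β→8)-4'-O-methylepigallocatechin. The route rests on cutting the C2–C3 bond of ring C of the middle flavan: C2, the benzylic carbon on O1, is traced to the carbonyl carbon of a 4-benzyloxybenzoate on the ring A phenol, and C3–C4 to an ortho allyl group. After methylenation of the ester, ring-closing metathesis joins C2 to C3 and closes the pyran ring as an achiral flav-2-ene; asymmetric hydroboration, oxidation and hydride reduction then set the 2,3-cis stereocentres. The same protected epiafzelechin serves as middle and top unit; two C4→C8 couplings and hydrogenolysis finish the trimer.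

Key step: step 5

Remark: flavan numbering (O1, C2, C3, C4, C4a to C8a, primed positions for ring B) is used for every unit; compounds 1, 2, 5 and 14 are taken as purchasable; electrophile 13 is used twice (steps 18 and 19).

Step 1
Reactants: 1 3,5-bis(benzyloxy)phenol; 2 allyl bromide
Product: 3 1-(allyloxy)-3,5-bis(benzyloxy)benzene
Conditions: K2CO3, acetone, reflux
Reagents that add atoms: none
Why: Williamson ether synthesis, the phenoxide displacing bromide from the allylic halide.

Step 2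
Reactants: 3 1-(allyloxy)-3,5-bis(benzyloxy)benzene
Product: 4 2-allyl-3,5-bis(benzyloxy)phenol
Conditions: N,N-diethylaniline, 195 °C, argon
Reagents that add atoms: none
Why: Aromatic Claisen [3,3] rearrangement; the two ortho positions are equivalent, so a single allylphenol should result, its allyl CH2 and CH becoming C4 and C3.

Step 3
Reactants: 4 2-allyl-3,5-bis(benzyloxy)phenol; 5 4-(benzyloxy)benzoic acid
Product: 6 2-allyl-3,5-bis(benzyloxy)phenyl 4-(benzyloxy)benzoate
Conditions: DCC, DMAP (cat.), CH2Cl2, 0 °C to rt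
Reagents that add atoms: none
Why: Steglich esterification places the future C2 (with ring B) on O1 as an ester carbonyl.

Step 4
Reactants: 6 2-allyl-3,5-bis(benzyloxy)phenyl 4-(benzyloxy)benzoate
Product: 7 2-allyl-1,5-bis(benzyloxy)-3-{[1-(4-(benzyloxy)phenyl)vinyl]oxy}benzene
Conditions: Cp2TiMe2 (dimethyltitanocene), toluene/THF, 65 °C, dark; filtration through basic alumina
Reagents that add atoms: dimethyltitanocene, C[Ti](C)(C1C=CC=C1)C1C=CC=C1
Why: Petasis methylenation (titanocene methylidene, oxatitanacyclobutane, loss of the titanium oxide) converts aryl benzoates into aryl α-styryl ethers and leaves the isolated allyl alkene untouched at this temperature.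

Step 5
Reactants: 7 2-allyl-1,5-bis(benzyloxy)-3-{[1-(4-(benzyloxy)phenyl)vinyl]oxy}benzene
Product: 8 5,7-bis(benzyloxy)-2-[4-(benzyloxy)phenyl]-4H-chromene
Conditions: second-generation Grubbs catalyst RuCl2(=CHPh)(PCy3)(H2IMes) (5 mol %), 1,4-benzoquinone (10 mol %), toluene (0.005 M), 70 °C, argon sparge
Reagents that add atoms: none
Why: Ring-closing olefin metathesis by the Chauvin mechanism: the ruthenium benzylidene first engages the unhindered allyl terminus, and the alkylidene then sitting on C3 undergoes intramolecular [2+2] cycloaddition with the 1,1-disubstituted enol ether and cycloreversion with loss of ethylene, joining C3 to the former ester carbon C2. The closest known reaction type is the ring-closing metathesis of olefinic enol ethers, made by ester methylenation, to cyclic enol ethers and 4H-chromenes. Ring C is closed as a six-membered ring through a ruthenacyclobutane, both alkene carbons ending up endocyclic. No stereocentre is created, since C2 and C3 become sp2 carbons of an achiral flav-2-ene; their configurations are set in steps 6 to 8. The step needs ring closure to outrun allyl-to-propenyl isomerisation (which would lead to a benzofuran) and intermolecular cross-metathesis; the ortho placement of both alkenes on ring A, high dilution with removal of ethylene, and benzoquinone as a scavenger of ruthenium hydrides should secure this. Acid is excluded throughout because 7 and 8 are hydrolytically labile aryl enol ethers.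

Step 6
Reactants: 8 5,7-bis(benzyloxy)-2-[4-(benzyloxy)phenyl]-4H-chromene
Product: 10 (2R,3S)-5,7-bis(benzyloxy)-2-[4-(benzyloxy)phenyl]chroman-3-ol, via chroman-3-yl(isopinocampheyl)borane 9 (not isolated)
Conditions: (IpcBH2)2·TMEDA [from (+)-α-pinene], BF3·OEt2, THF, 25 °C; then 8, −25 °C; then NaOH, H2O2, 0 °C to rt
Reagents that add atoms: hydrogen peroxide, OO
Why: Brown asymmetric hydroboration: boron adds to C3 (β to O1, the less substituted carbon) and hydrogen to C2 in a syn fashion, the pinene-derived borane selecting the alkene face (sense assigned by analogy with 1-arylcycloalkenes, to be confirmed on the product), and oxidation with retention should give the 2,3-trans (2R,3S) alcohol.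

Step 7
Reactants: 10 (2R,3S)-5,7-bis(benzyloxy)-2-[4-(benzyloxy)phenyl]chroman-3-ol
Product: 11 (2R)-5,7-bis(benzyloxy)-2-[4-(benzyloxy)phenyl]chroman-3-one
Conditions: Dess–Martin periodinane, CH2Cl2 (water-saturated), rt
Reagents that add atoms: none
Why: Dess–Martin oxidation under near-neutral conditions should give the flavan-3-one without enolisation at C2.

Step 8
Reactants: 11 (2R)-5,7-bis(benzyloxy)-2-[4-(benzyloxy)phenyl]chroman-3-one
Product: 12 (2R,3R)-5,7-bis(benzyloxy)-2-[4-(benzyloxy)phenyl]chroman-3-ol (5,7,4'-tri-O-benzylepiafzelechin)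
Conditions: LiBH(s-Bu)3 (L-Selectride), LiBr, THF, −78 °C; then H2O
Reagents that add atoms: none
Why: The bulky hydride attacks the carbonyl from the face opposite the 2-aryl group, so the new C3 hydroxyl should be cis to it (substrate-controlled ketone reduction, the standard trans-to-cis inversion of benzylated flavan-3-ols).

Step 9
Reactants: 12 (2R,3R)-5,7-bis(benzyloxy)-2-[4-(benzyloxy)phenyl]chroman-3-ol
Product: 13 (2R,3R,4S)-5,7-bis(benzyloxy)-2-[4-(benzyloxy)phenyl]-4-(2-hydroxyethoxy)chroman-3-ol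
Conditions: DDQ, ethylene glycol, CH2Cl2, rt
Reagents that add atoms: ethylene glycol, OCCO
Why: DDQ benzylic oxidation removes hydride from C4 to give a cation stabilised by the three oxygens of ring A, and the glycol should add anti to the cis 2-aryl and 3-hydroxyl groups (4β).

Step 10
Reactants: 14 3,5-dihydroxy-4-methoxybenzoic acid
Product: 15 benzyl 3,5-bis(benzyloxy)-4-methoxybenzoate
Conditions: BnBr, K2CO3, DMF, 60 °C
Reagents that add atoms: benzyl bromide, BrCc1ccccc1
Why: Williamson alkylation of both phenoxides and the carboxylate.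

Step 11
Reactants: 15 benzyl 3,5-bis(benzyloxy)-4-methoxybenzoate
Product: 16 3,5-bis(benzyloxy)-4-methoxybenzoic acid
Conditions: KOH, THF/MeOH/H2O, 60 °C; then aq. HCl
Reagents that add atoms: potassium hydroxide, [K+].[OH-]
Why: Saponification cleaves only the benzyl ester, the aryl benzyl ethers being inert to hydroxide.

Step 12
Reactants: 4 2-allyl-3,5-bis(benzyloxy)phenol; 16 3,5-bis(benzyloxy)-4-methoxybenzoic acid
Product: 17 2-allyl-3,5-bis(benzyloxy)phenyl 3,5-bis(benzyloxy)-4-methoxybenzoate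
Conditions: DCC, DMAP (cat.), CH2Cl2, 0 °C to rt
Reagents that add atoms: none
Why: Steglich esterification, as in step 3.

Step 13
Reactants: 17 2-allyl-3,5-bis(benzyloxy)phenyl 3,5-bis(benzyloxy)-4-methoxybenzoate
Product: 18 2-allyl-1,5-bis(benzyloxy)-3-{[1-(3,5-bis(benzyloxy)-4-methoxyphenyl)vinyl]oxy}benzene
Conditions: Cp2TiMe2 (dimethyltitanocene), toluene/THF, 65 °C, dark; filtration through basic alumina
Reagents that add atoms: dimethyltitanocene, C[Ti](C)(C1C=CC=C1)C1C=CC=C1
Why: Petasis methylenation of the aryl ester, as in step 4.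

Step 14
Reactants: 18 2-allyl-1,5-bis(benzyloxy)-3-{[1-(3,5-bis(benzyloxy)-4-methoxyphenyl)vinyl]oxy}benzene
Product: 19 5,7-bis(benzyloxy)-2-[3,5-bis(benzyloxy)-4-methoxyphenyl]-4H-chromene
Conditions: second-generation Grubbs catalyst RuCl2(=CHPh)(PCy3)(H2IMes) (5 mol %), 1,4-benzoquinone (10 mol %), toluene (0.005 M), 70 °C, argon sparge
Reagents that add atoms: none
Why: Ring-closing metathesis of the enol ether with the allyl group, as in step 5, should close ring C of the bottom unit.

Step 15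
Reactants: 19 5,7-bis(benzyloxy)-2-[3,5-bis(benzyloxy)-4-methoxyphenyl]-4H-chromene
Product: 21 (2R,3S)-5,7-bis(benzyloxy)-2-[3,5-bis(benzyloxy)-4-methoxyphenyl]chroman-3-ol, via chroman-3-yl(isopinocampheyl)borane 20 (not isolated)
Conditions: (IpcBH2)2·TMEDA [from (+)-α-pinene], BF3·OEt2, THF, 25 °C; then 19, −25 °C; then NaOH, H2O2, 0 °C to rt
Reagents that add atoms: hydrogen peroxide, OO
Why: Brown asymmetric hydroboration with syn addition (boron to C3) and oxidation with retention, as in step 6, should give the 2,3-trans (2R,3S) alcohol.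

Step 16
Reactants: 21 (2R,3S)-5,7-bis(benzyloxy)-2-[3,5-bis(benzyloxy)-4-methoxyphenyl]chroman-3-ol
Product: 22 (2R)-5,7-bis(benzyloxy)-2-[3,5-bis(benzyloxy)-4-methoxyphenyl]chroman-3-one
Conditions: Dess–Martin periodinane, CH2Cl2 (water-saturated), rt
Reagents that add atoms: none
Why: Dess–Martin oxidation, as in step 7.

Step 17
Reactants: 22 (2R)-5,7-bis(benzyloxy)-2-[3,5-bis(benzyloxy)-4-methoxyphenyl]chroman-3-one
Product: 23 (2R,3R)-5,7-bis(benzyloxy)-2-[3,5-bis(benzyloxy)-4-methoxyphenyl]chroman-3-ol (5,7,3',5'-tetra-O-benzyl-4'-O-methylepigallocatechin)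
Conditions: LiBH(s-Bu)3 (L-Selectride), LiBr, THF, −78 °C; then H2O
Reagents that add atoms: none
Why: Hydride delivery anti to the 2-aryl group should give the 2,3-cis alcohol, as in step 8.

Step 18
Reactants: 13 (2R,3R,4S)-5,7-bis(benzyloxy)-2-[4-(benzyloxy)phenyl]-4-(2-hydroxyethoxy)chroman-3-ol; 23 (2R,3R)-5,7-bis(benzyloxy)-2-[3,5-bis(benzyloxy)-4-methoxyphenyl]chroman-3-ol
Product: 24 5,7,4'-tri-O-benzylepiafzelechin-(4β→8)-5,7,3',5'-tetra-O-benzyl-4'-O-methylepigallocatechin; upper unit (2R,3R,4R), lower unit (2R,3R)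
Conditions: TiCl4, 23 (4 equiv, excess recovered), CH2Cl2/THF (9:1), 0 °C; then H2O
Reagents that add atoms: none
Why: Lewis acid ionisation of the chelating 4-(2-hydroxyethoxy) group gives the flavan-4-yl cation, which undergoes Friedel–Crafts attack by the most nucleophilic position C8 of 23, anti to the cis 2-aryl and 3-hydroxyl groups (3,4-trans, 4β).

Step 19
Reactants: 13 (2R,3R,4S)-5,7-bis(benzyloxy)-2-[4-(benzyloxy)phenyl]-4-(2-hydroxyethoxy)chroman-3-ol; 24 the dimer of step 18
Product: 25 deca-O-benzyl trimer, 5,7,4'-tri-O-benzylepiafzelechin-(4β→8)-5,7,4'-tri-O-benzylepiafzelechin-(4β→8)-5,7,3',5'-tetra-O-benzyl-4'-O-methylepigallocatechin; top unit (2R,3R,4R), middle unit (2R,3R,4S), bottom unit (2R,3R)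
Conditions: TiCl4, 24 (3 equiv, excess recovered), CH2Cl2/THF (9:1), 0 °C; then H2O
Reagents that add atoms: none
Why: The same cationic Friedel–Crafts coupling; C8 of the upper unit of 24 is the most accessible electron-rich position of the dimer, and attack anti to the 3-hydroxyl of the donor should again give the 4β bond.

Step 20
Reactants: 25 deca-O-benzyl trimer
Product: 26 epiafzelechin-(4β→8)-epiafzelechin-(4β→8)-4'-O-methylepigallocatechin (CNP0146516.1)
Conditions: H2 (1 atm), Pd(OH)2/C, THF/MeOH/H2O, rt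
Reagents that add atoms: none
Why: Hydrogenolysis should cleave all ten benzyl ethers while the methyl ether, the secondary alcohols and the interflavan bonds are retained.

Compound list
1 | 3,5-bis(benzyloxy)phenol | Oc1cc(OCc2ccccc2)cc(OCc2ccccc2)c1 | starting material
2 | allyl bromide | C=CCBr | starting material
3 | 1-(allyloxy)-3,5-bis(benzyloxy)benzene | C=CCOc1cc(OCc2ccccc2)cc(OCc2ccccc2)c1 | intermediate
4 | 2-allyl-3,5-bis(benzyloxy)phenol | C=CCc1c(O)cc(OCc2ccccc2)cc1OCc1ccccc1 | intermediate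
5 | 4-(benzyloxy)benzoic acid | OC(=O)c1ccc(OCc2ccccc2)cc1 | starting material
6 | 2-allyl-3,5-bis(benzyloxy)phenyl 4-(benzyloxy)benzoate | C=CCc1c(OC(=O)c2ccc(OCc3ccccc3)cc2)cc(OCc2ccccc2)cc1OCc1ccccc1 | intermediate
7 | 2-allyl-1,5-bis(benzyloxy)-3-{[1-(4-(benzyloxy)phenyl)vinyl]oxy}benzene | C=CCc1c(OC(=C)c2ccc(OCc3ccccc3)cc2)cc(OCc2ccccc2)cc1OCc1ccccc1 | intermediate
8 | 5,7-bis(benzyloxy)-2-[4-(benzyloxy)phenyl]-4H-chromene | c1ccc(COc2ccc(C3=CCc4c(OCc5ccccc5)cc(OCc5ccccc5)cc4O3)cc2)cc1 | intermediate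
9 | {5,7-bis(benzyloxy)-2-[4-(benzyloxy)phenyl]chroman-3-yl}(isopinocampheyl)borane; boron at C3 trans to the 2-aryl group, same configuration as 10, isopinocampheyl from (+)-α-pinene | C[C@@H]1[C@H]2C[C@H](C2(C)C)C[C@H]1B[C@H]1Cc2c(OCc3ccccc3)cc(OCc3ccccc3)cc2O[C@@H]1c1ccc(OCc2ccccc2)cc1 | intermediate
10 | (2R,3S)-5,7-bis(benzyloxy)-2-[4-(benzyloxy)phenyl]chroman-3-ol | c1ccc(COc2ccc([C@H]3Oc4cc(OCc5ccccc5)cc(OCc5ccccc5)c4C[C@@H]3O)cc2)cc1 | intermediate
11 | (2R)-5,7-bis(benzyloxy)-2-[4-(benzyloxy)phenyl]chroman-3-one | c1ccc(COc2ccc([C@H]3Oc4cc(OCc5ccccc5)cc(OCc5ccccc5)c4CC3=O)cc2)cc1 | intermediate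
12 | (2R,3R)-5,7-bis(benzyloxy)-2-[4-(benzyloxy)phenyl]chroman-3-ol | c1ccc(COc2ccc([C@H]3Oc4cc(OCc5ccccc5)cc(OCc5ccccc5)c4C[C@H]3O)cc2)cc1 | intermediate
13 | (2R,3R,4S)-5,7-bis(benzyloxy)-2-[4-(benzyloxy)phenyl]-4-(2-hydroxyethoxy)chroman-3-ol | c1ccc(COc2ccc([C@H]3Oc4cc(OCc5ccccc5)cc(OCc5ccccc5)c4[C@H](OCCO)[C@H]3O)cc2)cc1 | intermediate
14 | 3,5-dihydroxy-4-methoxybenzoic acid | COc1c(O)cc(C(=O)O)cc1O | starting material
15 | benzyl 3,5-bis(benzyloxy)-4-methoxybenzoate | COc1c(OCc2ccccc2)cc(C(=O)OCc2ccccc2)cc1OCc1ccccc1 | intermediate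
16 | 3,5-bis(benzyloxy)-4-methoxybenzoic acid | COc1c(OCc2ccccc2)cc(C(=O)O)cc1OCc1ccccc1 | intermediate
17 | 2-allyl-3,5-bis(benzyloxy)phenyl 3,5-bis(benzyloxy)-4-methoxybenzoate | C=CCc1c(OC(=O)c2cc(OCc3ccccc3)c(OC)c(OCc3ccccc3)c2)cc(OCc2ccccc2)cc1OCc1ccccc1 | intermediate
18 | 2-allyl-1,5-bis(benzyloxy)-3-{[1-(3,5-bis(benzyloxy)-4-methoxyphenyl)vinyl]oxy}benzene | C=CCc1c(OC(=C)c2cc(OCc3ccccc3)c(OC)c(OCc3ccccc3)c2)cc(OCc2ccccc2)cc1OCc1ccccc1 | intermediate
19 | 5,7-bis(benzyloxy)-2-[3,5-bis(benzyloxy)-4-methoxyphenyl]-4H-chromene | COc1c(OCc2ccccc2)cc(C2=CCc3c(OCc4ccccc4)cc(OCc4ccccc4)cc3O2)cc1OCc1ccccc1 | intermediate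
20 | {5,7-bis(benzyloxy)-2-[3,5-bis(benzyloxy)-4-methoxyphenyl]chroman-3-yl}(isopinocampheyl)borane; boron at C3 trans to the 2-aryl group, same configuration as 21, isopinocampheyl from (+)-α-pinene | C[C@@H]1[C@H]2C[C@H](C2(C)C)C[C@H]1B[C@H]1Cc2c(OCc3ccccc3)cc(OCc3ccccc3)cc2O[C@@H]1c1cc(OCc2ccccc2)c(OC)c(OCc2ccccc2)c1 | intermediate
21 | (2R,3S)-5,7-bis(benzyloxy)-2-[3,5-bis(benzyloxy)-4-methoxyphenyl]chroman-3-ol | COc1c(OCc2ccccc2)cc([C@H]2Oc3cc(OCc4ccccc4)cc(OCc4ccccc4)c3C[C@@H]2O)cc1OCc1ccccc1 | intermediate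
22 | (2R)-5,7-bis(benzyloxy)-2-[3,5-bis(benzyloxy)-4-methoxyphenyl]chroman-3-one | COc1c(OCc2ccccc2)cc([C@H]2Oc3cc(OCc4ccccc4)cc(OCc4ccccc4)c3CC2=O)cc1OCc1ccccc1 | intermediate
23 | (2R,3R)-5,7-bis(benzyloxy)-2-[3,5-bis(benzyloxy)-4-methoxyphenyl]chroman-3-ol | COc1c(OCc2ccccc2)cc([C@H]2Oc3cc(OCc4ccccc4)cc(OCc4ccccc4)c3C[C@H]2O)cc1OCc1ccccc1 | intermediate
24 | hepta-O-benzyl dimer, tri-O-benzylepiafzelechin-(4β→8)-tetra-O-benzyl-4'-O-methylepigallocatechin; upper unit (2R,3R,4R), lower unit (2R,3R) | COc1c(OCc7ccccc7)cc([C@H]2Oc3c(c(OCc7ccccc7)cc(OCc7ccccc7)c3[C@H]3c4c(OCc7ccccc7)cc(OCc7ccccc7)cc4O[C@H](c4ccc(OCc7ccccc7)cc4)[C@@H]3O)C[C@H]2O)cc1OCc7ccccc7 | intermediate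
25 | deca-O-benzyl trimer; top unit (2R,3R,4R), middle unit (2R,3R,4S), bottom unit (2R,3R), both interflavan bonds 4β→8 | COc1c(OCc7ccccc7)cc([C@H]2Oc3c(c(OCc7ccccc7)cc(OCc7ccccc7)c3[C@H]3c4c(OCc7ccccc7)cc(OCc7ccccc7)c([C@H]5c6c(OCc7ccccc7)cc(OCc7ccccc7)cc6O[C@H](c6ccc(OCc7ccccc7)cc6)[C@@H]5O)c4O[C@H](c4ccc(OCc7ccccc7)cc4)[C@@H]3O)C[C@H]2O)cc1OCc7ccccc7 | intermediate
26 | epiafzelechin-(4β→8)-epiafzelechin-(4β→8)-4'-O-methylepigallocatechin; top unit (2R,3R,4R), middle unit (2R,3R,4S), bottom unit (2R,3R) | COc1c(O)cc([C@H]2Oc3c(c(O)cc(O)c3[C@H]3c4c(O)cc(O)c([C@H]5c6c(O)cc(O)cc6O[C@H](c6ccc(O)cc6)[C@@H]5O)c4O[C@H](c4ccc(O)cc4)[C@@H]3O)C[C@H]2O)cc1O | target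

Total step count: 20. Longest linear sequence: 12 steps (steps 1 to 9, then 18, 19 and 20).

Steps most likely to fail

Step 5 (the ring closure). The ruthenium alkylidene may be diverted into isomerisation of the allyl group to a propenyl group, which would lead to ring closure one carbon short, or it may rest as an unreactive heteroatom-stabilised carbene on the electron-rich enol ether so that the ring does not close. The fallback sets out from ester 6 and avoids both the enol ether 7 and ruthenium. A titanium ethylidene generated under Takai–Utimoto conditions (TiCl4, Zn, PbCl2 (cat.), TMEDA, CH3CHBr2, THF/CH2Cl2, 65 °C) should exchange with the allyl terminus, and the titanium alkylidene then sitting on C3 should olefinate the ester carbonyl C2 intramolecularly (olefinic ester cyclisation). This comes back to the route at 8 and makes no new compound (F0).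

Step 6 (asymmetric hydroboration). Enantiofacial discrimination of the flat 2-aryl enol ether by the chiral borane may be insufficient. The fallback sets out from alcohol 10 as obtained, whatever its enantiomeric purity, that is 10 accompanied by its mirror image (2S,3R)-5,7-bis(benzyloxy)-2-[4-(benzyloxy)phenyl]chroman-3-ol F1. Oxidation as in step 7 gives ketone 11 accompanied by (2S)-5,7-bis(benzyloxy)-2-[4-(benzyloxy)phenyl]chroman-3-one F2. Stereocontrol then moves from the alkene to the ketone: a Noyori asymmetric hydrogenation under dynamic kinetic resolution (RuCl2[(S)-xylbinap][(S)-daipen] or its antipode, whichever delivers the 3R series, KOt-Bu, i-PrOH, H2) should equilibrate C2 through the enolate while one ketone enantiomer is reduced to the cis alcohol. This comes back to the route at 12 and replaces steps 7 and 8.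

Step 19 (second coupling). The cation from 13 may be captured by C8 of a second molecule of 13 instead of the valuable dimer 24, giving chain growth and oligomer mixtures. The fallback sets out from 12 and blocks that position. NBS in CH2Cl2 at −78 °C should give (2R,3R)-5,7-bis(benzyloxy)-2-[4-(benzyloxy)phenyl]-8-bromochroman-3-ol F3. DDQ and ethylene glycol as in step 9 should give (2R,3R,4S)-5,7-bis(benzyloxy)-2-[4-(benzyloxy)phenyl]-8-bromo-4-(2-hydroxyethoxy)chroman-3-ol F4. TiCl4 coupling of this capped electrophile with 24, now needed only in slight excess, should give the 8-bromo derivative of trimer 25 (bromine at C8 of the top unit) F5. Hydrogenolysis with H2, Pd(OH)2/C and Et3N removes the bromine together with the benzyl groups and comes back to the route at 26.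

Further compounds
F0 | step 5 | none | none
F1 | step 6 | (2S,3R)-5,7-bis(benzyloxy)-2-[4-(benzyloxy)phenyl]chroman-3-ol | c1ccc(COc2ccc([C@@H]3Oc4cc(OCc5ccccc5)cc(OCc5ccccc5)c4C[C@H]3O)cc2)cc1
F2 | step 6 | (2S)-5,7-bis(benzyloxy)-2-[4-(benzyloxy)phenyl]chroman-3-one | c1ccc(COc2ccc([C@@H]3Oc4cc(OCc5ccccc5)cc(OCc5ccccc5)c4CC3=O)cc2)cc1
F3 | step 19 | (2R,3R)-5,7-bis(benzyloxy)-2-[4-(benzyloxy)phenyl]-8-bromochroman-3-ol | c1ccc(COc2ccc([C@H]3Oc4c(Br)c(OCc5ccccc5)cc(OCc5ccccc5)c4C[C@H]3O)cc2)cc1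
F4 | step 19 | (2R,3R,4S)-5,7-bis(benzyloxy)-2-[4-(benzyloxy)phenyl]-8-bromo-4-(2-hydroxyethoxy)chroman-3-ol | c1ccc(COc2ccc([C@H]3Oc4c(Br)c(OCc5ccccc5)cc(OCc5ccccc5)c4[C@H](OCCO)[C@H]3O)cc2)cc1
F5 | step 19 | 8-bromo derivative of trimer 25, bromine at C8 of the top unit | COc1c(OCc7ccccc7)cc([C@H]2Oc3c(c(OCc7ccccc7)cc(OCc7ccccc7)c3[C@H]3c4c(OCc7ccccc7)cc(OCc7ccccc7)c([C@H]5c6c(OCc7ccccc7)cc(OCc7ccccc7)c(Br)c6O[C@H](c6ccc(OCc7ccccc7)cc6)[C@@H]5O)c4O[C@H](c4ccc(OCc7ccccc7)cc4)[C@@H]3O)C[C@H]2O)cc1OCc7ccccc7
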